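**Retrosynthetic overview**

1. Ring locants used throughout: C1 = C=O flanked by C2 (C–OH) and C6 (C–nonadecyl); C3 = C–CH3; C4 = C=O; C5 = C–H. The target should come from oxidation of benzene-1,2,4-triol 14, and 14 from Dakin oxidation of 2,4-dihydroxybenzaldehyde 12, whose formyl group on C1 is a removable activating group that is exchanged for the C1 oxygen.
2. Key disconnection: the only ring is closed in one Diels–Alder/aromatisation between diene 9 (C5–C4–C3–C2, made from methyl 2-methylacetoacetate) and docos-2-ynal 5 (C6–C1 plus the formyl carbon). This forms the C5–C6 bond (the ring C=C that carries the chain) and the C1–C2 bond (carbonyl carbon to hydroxyl-bearing carbon).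
3. Enabling feature: the oxygens on C2 and C4 stand 1,3 to each other across the methyl-bearing C3, which is a masked 2-methylacetoacetate. C6(nonadecyl)–C1(O) maps onto the β- and α-carbons of a 2-alkynal, whose CHO is later replaced by OH with retention of the ring carbon.
4. Ring order: a single six-membered carbocycle, formed in step 5; steps 1–4 build the two halves and steps 6–7 adjust the oxidation level.

Key step: step 5

Assumption (remark on the chemistry): silyl enol ether 7, dienolate 8 and diene 9 are used as E/Z mixtures and cycloadduct 10 is racemic; this has no consequence because these carbons all become aromatic and the target has no stereocentre.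

**Route**

Step 1
Reactants: 1 1-bromononadecane
Product: 2 henicos-1-yne
Conditions: LiC≡CH·H2NCH2CH2NH2 (1.5 equiv), DMSO/THF, 10 → 25 °C
Reagents that add atoms: lithium acetylide ethylenediamine complex, [Li]C#C.NCCN
Why: SN2 alkylation of an acetylide anion by an unhindered primary bromide in a dipolar aprotic medium is the standard entry to long-chain terminal alkynes.

Step 2
Reactants: 2 henicos-1-yne
Product: 5 docos-2-ynal, via lithium acetylide 3 (not isolated), via hemiaminal alkoxide 4 (not isolated)
Conditions: n-BuLi, THF, −20 °C; DMF, −20 → 20 °C; inverse quench into 10% aq. KH2PO4/MTBE, 0 °C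
Reagents that add atoms: N,N-dimethylformamide, CN(C)C=O
Why: Formylation of a lithium acetylide with DMF (Bouveault-type formylation) gives a tetrahedral adduct that is stable until the buffered inverse quench, which should release the ynal while protonating dimethylamine before it can add to the triple bond.

Step 3
Reactants: 6 methyl 2-methyl-3-oxobutanoate
Product: 7 methyl 2-methyl-3-(trimethylsilyloxy)but-2-enoate
Conditions: Me3SiCl, Et3N, PhMe, 20 °C
Reagents that add atoms: chlorotrimethylsilane, C[Si](C)(C)Cl
Why: Soft enolisation of the β-ketoester with Et3N and O-silylation gives the silyl enol ether, the first stage of the Chan-type bis(silyloxy)diene synthesis.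

Step 4
Reactants: 7 methyl 2-methyl-3-(trimethylsilyloxy)but-2-enoate
Product: 9 1-methoxy-2-methyl-1,3-bis(trimethylsilyloxy)buta-1,3-diene, via lithium dienolate 8 (not isolated)
Conditions: LiN(iPr)2, THF, −78 °C; Me3SiCl, −78 → 20 °C; used freshly, moisture excluded
Reagents that add atoms: chlorotrimethylsilane, C[Si](C)(C)Cl
Why: Kinetic γ-deprotonation of the vinylogous ester and O-silylation of the dienolate (silyl ketene acetal formation) is the established preparation of 2-alkyl-1,3-bis(silyloxy)-1,3-dienes.

Step 5
Reactants: 5 docos-2-ynal; 9 1-methoxy-2-methyl-1,3-bis(trimethylsilyloxy)buta-1,3-diene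
Product: 12 2,4-dihydroxy-3-methyl-6-nonadecylbenzaldehyde, via cyclohexadiene cycloadduct 10 (not isolated), via bis(trimethylsilyl) ether 11 (not isolated)
Conditions: 9 (1.5 equiv), PhMe, 0 → 60 °C, under argon, no Lewis acid; then 1 M HCl, THF, 20 °C
Reagents that add atoms: none
Why: This is a normal-electron-demand Diels–Alder reaction (possibly asynchronous, Mukaiyama–Michael-like) in which the electron-rich 1,1,3-trioxygenated diene 9 adds across the C≡C of the electron-poor ynal 5, after which cycloadduct 10 should aromatise by 1,4-elimination of methanol and the acidic work-up should cleave both silyl ethers. The closest known reaction type is the Diels–Alder benzannulation of Brassard- and Chan-type silyloxy ketene acetal dienes with conjugated acetylenic carbonyl compounds, which delivers 6-alkyl-2,4-dioxygenated benzoyl derivatives. The only ring of the target, the six-membered carbocycle, is closed by this intermolecular [4+2] cycloaddition, which forms the bond from the diene CH2 terminus (future C5) to the chain-bearing alkyne carbon (future C6) and the bond from the ketene acetal carbon (future C2) to the formyl-bearing alkyne carbon (future C1). No stereocentre has to be controlled, because the single sp3 acetal carbon of racemic 10 is flattened on aromatisation. The step needs regioselectivity and chemoselectivity for C≡C over C=O: the largest HOMO coefficient of 9 lies on its CH2 terminus and the largest LUMO coefficient of 5 on its β-carbon, which places the nonadecyl chain next to C5–H and the formyl group next to the C2 oxygen, and the absence of any Lewis acid in a non-polar solvent disfavours hetero-Diels–Alder or aldol attack at the aldehyde.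

Step 6
Reactants: 12 2,4-dihydroxy-3-methyl-6-nonadecylbenzaldehyde
Product: 14 3-methyl-6-nonadecylbenzene-1,2,4-triol, via aryl formate 13 (not isolated)
Conditions: 30% H2O2 (1.05 equiv), 1 M NaOH, degassed THF/H2O, 0 °C, under argon; then 1 M HCl; crude triol carried on without exposure to air
Reagents that add atoms: hydrogen peroxide, OO
Why: In this Dakin oxidation hydroperoxide adds to the aldehyde, the aryl group activated by ortho and para phenoxides migrates to oxygen with retention of the ring carbon, and the aryl formate is saponified in situ, while exclusion of air and the small excess of H2O2 protect the triol.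

Step 7
Reactants: 14 3-methyl-6-nonadecylbenzene-1,2,4-triol
Product: 15 Capiquinone C (2-hydroxy-3-methyl-6-nonadecylcyclohexa-2,5-diene-1,4-dione)
Conditions: FeCl3 (2.2 equiv), EtOH/0.1 M HCl, 20 °C
Reagents that add atoms: none
Why: Oxidation of a hydroquinone to a para-benzoquinone by FeCl3 removes two electrons and two protons from the 1,4-dihydroxy pair, and the 2-hydroxyl remains as the vinylogous acid of the 2-hydroxy-1,4-benzoquinone.

**Compound list**

1 | 1-bromononadecane | CCCCCCCCCCCCCCCCCCCBr | starting material
2 | henicos-1-yne | CCCCCCCCCCCCCCCCCCCC#C | intermediate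
3 | lithium henicos-1-yn-1-ide | CCCCCCCCCCCCCCCCCCCC#C[Li] | intermediate (not isolated)
4 | lithium 1-(dimethylamino)docos-2-yn-1-olate | CCCCCCCCCCCCCCCCCCCC#CC(O[Li])N(C)C | intermediate (not isolated)
5 | docos-2-ynal | CCCCCCCCCCCCCCCCCCCC#CC=O | intermediate
6 | methyl 2-methyl-3-oxobutanoate | COC(=O)C(C)C(C)=O | starting material
7 | methyl 2-methyl-3-(trimethylsilyloxy)but-2-enoate (E/Z mixture) | COC(=O)C(C)=C(C)O[Si](C)(C)C | intermediate
8 | lithium 1-methoxy-2-methyl-3-(trimethylsilyloxy)buta-1,3-dien-1-olate | C=C(O[Si](C)(C)C)C(C)=C(OC)O[Li] | intermediate (not isolated)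
9 | 1-methoxy-2-methyl-1,3-bis(trimethylsilyloxy)buta-1,3-diene (E/Z mixture) | C=C(O[Si](C)(C)C)C(C)=C(OC)O[Si](C)(C)C | intermediate
10 | 6-methoxy-5-methyl-2-nonadecyl-4,6-bis(trimethylsilyloxy)cyclohexa-1,4-diene-1-carbaldehyde (racemic) | O=CC1=C(CCCCCCCCCCCCCCCCCCC)CC(O[Si](C)(C)C)=C(C)C1(OC)O[Si](C)(C)C | intermediate (not isolated)
11 | 3-methyl-6-nonadecyl-2,4-bis(trimethylsilyloxy)benzaldehyde | O=Cc1c(CCCCCCCCCCCCCCCCCCC)cc(O[Si](C)(C)C)c(C)c1O[Si](C)(C)C | intermediate (not isolated)
12 | 2,4-dihydroxy-3-methyl-6-nonadecylbenzaldehyde | O=Cc1c(CCCCCCCCCCCCCCCCCCC)cc(O)c(C)c1O | intermediate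
13 | 2,4-dihydroxy-3-methyl-6-nonadecylphenyl formate | O=COc1c(CCCCCCCCCCCCCCCCCCC)cc(O)c(C)c1O | intermediate (not isolated)
14 | 3-methyl-6-nonadecylbenzene-1,2,4-triol | Oc1c(CCCCCCCCCCCCCCCCCCC)cc(O)c(C)c1O | intermediate
15 | Capiquinone C, 2-hydroxy-3-methyl-6-nonadecylcyclohexa-2,5-diene-1,4-dione | CCCCCCCCCCCCCCCCCCCC1=CC(=O)C(C)=C(O)C1=O | target

**Summary**

Total step count: 7.
Longest linear sequence: 5 steps (steps 1, 2, 5, 6, 7; the branch 3, 4, 5, 6, 7 is equally long).

**Three steps most likely to fail, with fallbacks**

Step 5 (key step). The process at risk is chemoselectivity and the mode of aromatisation: the diene may attack the formyl carbon (vinylogous aldol or hetero-Diels–Alder) instead of the triple bond, or the cycloadduct may lose trimethylsilanol instead of methanol. The fallback sets out from compound 2 and comes back to the route at compound 15; it keeps the same ring construction but uses an ester as the activating group and installs the C1 oxygen by late phenol oxidation. Lithium acetylide 3 (n-BuLi, THF) is quenched with ClCO2Me to give methyl docos-2-ynoate F1. Heating F1 with diene 9 (PhMe, 110 °C) should give the cycloadduct methyl 6-methoxy-5-methyl-2-nonadecyl-4,6-bis(trimethylsilyloxy)cyclohexa-1,4-diene-1-carboxylate F2, which loses methanol to methyl 3-methyl-6-nonadecyl-2,4-bis(trimethylsilyloxy)benzoate F3 and on HCl work-up gives methyl 2,4-dihydroxy-3-methyl-6-nonadecylbenzoate F4. Saponification (KOH, aqueous ethylene glycol, 120 °C) gives 2,4-dihydroxy-3-methyl-6-nonadecylbenzoic acid F5, which decarboxylates on further heating to 2-methyl-5-nonadecylbenzene-1,3-diol F6. Teuber oxidation of F6 with (KSO3)2NO (KH2PO4 buffer, acetone/H2O) at the free position para to one hydroxyl should give 15.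

Step 6. The process at risk is over-oxidation: the very electron-rich triol may autoxidise under the alkaline peroxide conditions and the resulting quinone may be degraded by hydroperoxide. The fallback sets out from compound 12 and comes back at compound 15; it carries the oxygens as methyl ethers so that the aryl migration gives a stable monophenol. Both phenols of 12 are methylated (Me2SO4, K2CO3, acetone, reflux) to 2,4-dimethoxy-3-methyl-6-nonadecylbenzaldehyde F7. Baeyer–Villiger oxidation (mCPBA, CH2Cl2) gives 2,4-dimethoxy-3-methyl-6-nonadecylphenyl formate F8, which is cleaved (KOH, MeOH/H2O) to 2,4-dimethoxy-3-methyl-6-nonadecylphenol F9. Oxidative demethylation of the para-methoxyphenol with (NH4)2Ce(NO3)6 in MeCN/H2O gives 2-methoxy-3-methyl-6-nonadecylcyclohexa-2,5-diene-1,4-dione F10, and hydrolysis of this vinylogous ester (aq. NaOH, MeOH; then HCl) should give 15.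

Step 2. The process at risk is conjugate addition of the dimethylamine released on collapse of the hemiaminal to the ynal during the quench, and oligomerisation of the ynal on isolation. The fallback sets out from compound 1 and comes back at compound 5; it brings in the formyl carbon as an acetal by C-alkylation, so that no amine is ever present. Commercial 3,3-diethoxyprop-1-yne is lithiated (n-BuLi, THF, −78 °C) to (3,3-diethoxyprop-1-yn-1-yl)lithium F11 and alkylated with bromide 1 (THF/DMPU, 0 → 25 °C) to 1,1-diethoxydocos-2-yne F12. Acetal hydrolysis (HCO2H/H2O, 20 °C) should then give 5.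

Further compounds
F1 | step 5 | methyl docos-2-ynoate | CCCCCCCCCCCCCCCCCCCC#CC(=O)OC
F2 | step 5 | methyl 6-methoxy-5-methyl-2-nonadecyl-4,6-bis(trimethylsilyloxy)cyclohexa-1,4-diene-1-carboxylate (racemic) | COC(=O)C1=C(CCCCCCCCCCCCCCCCCCC)CC(O[Si](C)(C)C)=C(C)C1(OC)O[Si](C)(C)C
F3 | step 5 | methyl 3-methyl-6-nonadecyl-2,4-bis(trimethylsilyloxy)benzoate | COC(=O)c1c(CCCCCCCCCCCCCCCCCCC)cc(O[Si](C)(C)C)c(C)c1O[Si](C)(C)C
F4 | step 5 | methyl 2,4-dihydroxy-3-methyl-6-nonadecylbenzoate | COC(=O)c1c(CCCCCCCCCCCCCCCCCCC)cc(O)c(C)c1O
F5 | step 5 | 2,4-dihydroxy-3-methyl-6-nonadecylbenzoic acid | OC(=O)c1c(CCCCCCCCCCCCCCCCCCC)cc(O)c(C)c1O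
F6 | step 5 | 2-methyl-5-nonadecylbenzene-1,3-diol | Cc1c(O)cc(CCCCCCCCCCCCCCCCCCC)cc1O
F7 | step 6 | 2,4-dimethoxy-3-methyl-6-nonadecylbenzaldehyde | O=Cc1c(CCCCCCCCCCCCCCCCCCC)cc(OC)c(C)c1OC
F8 | step 6 | 2,4-dimethoxy-3-methyl-6-nonadecylphenyl formate | O=COc1c(CCCCCCCCCCCCCCCCCCC)cc(OC)c(C)c1OC
F9 | step 6 | 2,4-dimethoxy-3-methyl-6-nonadecylphenol | Oc1c(CCCCCCCCCCCCCCCCCCC)cc(OC)c(C)c1OC
F10 | step 6 | 2-methoxy-3-methyl-6-nonadecylcyclohexa-2,5-diene-1,4-dione | CCCCCCCCCCCCCCCCCCCC1=CC(=O)C(C)=C(OC)C1=O
F11 | step 2 | (3,3-diethoxyprop-1-yn-1-yl)lithium | [Li]C#CC(OCC)OCC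
F12 | step 2 | 1,1-diethoxydocos-2-yne | CCCCCCCCCCCCCCCCCCCC#CC(OCC)OCC
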